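Percent of the Z charged is the unit I count in, because Z is the limiting reagent, charged at 12 mM against 48.0 mM of L, and its ledger has to close at 100.

| flask | Z | L | remark | time |
|---|---|---|---|---|
| alpha | 12 mM | 48 mM | the very flask that is asked about, followed so far |  |
| beta | 12 mM | 96 mM | run made earlier |  |
| flask | 12 mM | 48.0 mM |  | 40 min |

| run | time / min | Z / % | J / % | E / % |
|---|---|---|---|---|
| alpha | 2.50 | 22 | 8 | 1 |
| alpha | 5.00 | 19 | 10 | 3 |
| alpha | 8.00 | 20 | 15 | 4 |
| alpha | 10.0 | 16 | 12 | 7 |
| alpha | 12.0 | 15 | 13 | 5 |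
| alpha | 15.0 | 14 | 13 | 10 |
| beta | 6.00 | 18 | 13 | 8 |
| beta | 12.0 | 10 | 10 | 11 |
| beta | 20.0 | 8 | 6 | 4 |
| beta | 25.0 | 5 | 6 | 4 |
| beta | 30.0 | 4 | 5 | 3 |
| beta | 40.0 | 4 | 4 | 1 |

(standard deviation of a reading: 1.5 percentage points)

- how much Z there is at 40 min, in percent of the Z charged
- how much J there is at 40 min, in percent of the Z charged
- how much E there is at 40 min, in percent of the Z charged
- how much D there is at 40 min, in percent of the Z charged



In alpha at 2.50 min, Z, J and E leave a gap of 69.0%. I expect D to form from E, and E reads 1%, far less than that gap, so I take the gap as a held form of Z, not as product. My quantity is the free share, Z over Z plus its held form: 24.2%, a reading with its scatter.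

Turn [L] first. By hand, with L in excess, doubling the charge should double the pseudo-first-order slope of ln[Z]. The scattered readings give less: 0.0362 min⁻¹ in alpha, 0.0627 min⁻¹ in beta, a factor of 1.73. Turn time next. By hand, the product of [L] and time should count, so beta at 20.0 min stands in for alpha at 40 min, and it reads Z 8%, J 6%, E 4%. Both runs charge the same Z, so they are silent on that setting.

I commit to those three readings. Dividing Z by the free share gives 33.1% for Z and held form together, which leaves 56.9% for whatever else is unseen. The forecast says Z 8%, J 8%, E 5% and D 79%, more D than my room, with the early gap “presumably as D”.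

The flask gives Z 8.51%, J 9.58%, E 6.68% and D 40.9%.

    Z + L → J (k = 0.0470 M⁻¹ s⁻¹)
    L + J → E (k = 0.0450 M⁻¹ s⁻¹)
    L + E → D (k = 0.0730 M⁻¹ s⁻¹)
    Z ⇌ Q (K = 3.10, k = 0.0730 s⁻¹)
    J ⇌ X (K = 1.90, k = 3.30 × 10⁻⁴ s⁻¹)

The held form is Q, and X stands at 7.58% at 40.0 min. The free share turns the computed Z into Q of 26.7%, and the ledger then leaves 48.6%, which D and X share: 48.5% together.

The same flask read at 1.5 h has Z 3.67%, J 4.81% and E 3.37%, so the free share leaves 76.7%. Computed, D is 67.1% and X 9.54%.

All runs come from a simulation with made-up constants.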